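**Plan**

- Retrosynthesis: the cuts are, in order, the para O–CH3 bond of the trimethoxyphenyl ring, the O1–C5 bond of the oxolane, the C5–aryl bond, the C4–C5 and C4–CH3 bonds, and the C2–C3 bond.
- Forward: an aldol reaction joins 3,4-dimethoxybenzaldehyde to a propionate unit (C2–C3); the acyl carbon becomes C4 and is built up to an isopropenyl group; hydroboration and sp3–sp2 coupling attach the silyl-protected 4-hydroxy-3,5-dimethoxyphenyl ring at C5. The oxolane, the only ring made, closes last at O1–C5, and one O-methylation finishes the route.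
- Stereochemistry: C2 and C3 come from an oxazolidinone-controlled syn aldol, C4 from a hydroboration steered by C3, and C5 from the ring closure steered by C2, C3 and C4.
- Enabling feature: with the oxolane numbered O1, C2 (3,4-dimethoxyphenyl), C3 and C4 (methyl), C5 (3,4,5-trimethoxyphenyl), the C5 aryl ring is the only one with a para oxygen between two methoxy groups. Kept as the free phenol, that ring alone can be oxidised to a para-quinone methide, and the methide carbon is C5, the one centre whose aryl group must end up trans to its neighbouring methyl.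

Key step: step 9

Remark: compounds 1, 2 and 9 are taken as purchasable, and the labels C2–C5 refer to the oxolane numbering of the target also in open-chain intermediates.

**Route**

Step 1
Reactants: 1 3,4-dimethoxybenzaldehyde; 2 (4S)-4-benzyl-3-propanoyl-1,3-oxazolidin-2-one
Product: 4 (4S)-4-benzyl-3-[(2S,3S)-3-(3,4-dimethoxyphenyl)-3-hydroxy-2-methylpropanoyl]-1,3-oxazolidin-2-one, via dibutylboron Z-enolate 3 (not isolated)
Conditions: Bu2BOTf, i-Pr2NEt, CH2Cl2, 0 °C; then 1, −78 → 0 °C; H2O2, pH 7 buffer, MeOH, 0 °C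
Reagents that add atoms: none
Why: In this Evans syn aldol reaction the Z-boron enolate should react through a closed Zimmerman–Traxler chair in which the benzyl group of the auxiliary shields one enolate face, so that the carbinol centre (later C2) and the methyl-bearing centre (later C3) are both set under auxiliary control.

Step 2
Reactants: 4 (4S)-4-benzyl-3-[(2S,3S)-3-(3,4-dimethoxyphenyl)-3-hydroxy-2-methylpropanoyl]-1,3-oxazolidin-2-one
Product: 5 (2S,3S)-3-(3,4-dimethoxyphenyl)-3-hydroxy-N-methoxy-N,2-dimethylpropanamide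
Conditions: MeNHOMe·HCl, AlMe3, CH2Cl2, −10 °C → rt
Reagents that add atoms: N,O-dimethylhydroxylamine hydrochloride, CNOC.Cl
Why: Aluminium-amide transamidation of an N-acyloxazolidinone to the Weinreb amide is assisted by the free β-hydroxyl and should release the auxiliary without touching either stereocentre.

Step 3
Reactants: 5 (2S,3S)-3-(3,4-dimethoxyphenyl)-3-hydroxy-N-methoxy-N,2-dimethylpropanamide
Product: 6 (2S,3S)-3-{[tert-butyl(dimethyl)silyl]oxy}-3-(3,4-dimethoxyphenyl)-N-methoxy-N,2-dimethylpropanamide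
Conditions: TBSOTf, 2,6-lutidine, CH2Cl2, −78 → 0 °C
Reagents that add atoms: tert-butyldimethylsilyl trifluoromethanesulfonate, CC(C)(C)[Si](C)(C)OS(=O)(=O)C(F)(F)F
Why: Silylation of the secondary benzylic alcohol with a silyl triflate and a hindered base is routine and blocks retro-aldol cleavage in the organometallic steps that follow.

Step 4
Reactants: 6 (2S,3S)-3-{[tert-butyl(dimethyl)silyl]oxy}-3-(3,4-dimethoxyphenyl)-N-methoxy-N,2-dimethylpropanamide
Product: 7 (3S,4S)-4-{[tert-butyl(dimethyl)silyl]oxy}-4-(3,4-dimethoxyphenyl)-3-methylbutan-2-one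
Conditions: MeMgBr, THF, −20 → 0 °C
Reagents that add atoms: methylmagnesium bromide, C[Mg]Br
Why: In this Weinreb ketone synthesis the chelated tetrahedral adduct should persist until work-up, which prevents over-addition and keeps the α-centre from enolising.

Step 5
Reactants: 7 (3S,4S)-4-{[tert-butyl(dimethyl)silyl]oxy}-4-(3,4-dimethoxyphenyl)-3-methylbutan-2-one
Product: 8 tert-butyl{[(1S,2R)-1-(3,4-dimethoxyphenyl)-2,3-dimethylbut-3-en-1-yl]oxy}dimethylsilane
Conditions: Ph3PCH3Br, KN(SiMe3)2, THF, 0 °C → rt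
Reagents that add atoms: methyltriphenylphosphonium bromide, C[P+](c1ccccc1)(c1ccccc1)c1ccccc1.[Br-]
Why: Wittig methylenation with the non-stabilised ylide, which is more nucleophilic than basic, should convert the methyl ketone into the 1,1-disubstituted alkene and leave the adjacent C3 centre intact.

Step 6
Reactants: 9 4-bromo-2,6-dimethoxyphenol
Product: 10 (4-bromo-2,6-dimethoxyphenoxy)tri(propan-2-yl)silane
Conditions: TIPSCl, imidazole, DMF, rt
Reagents that add atoms: chlorotri(propan-2-yl)silane, CC(C)[Si](Cl)(C(C)C)C(C)C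
Why: Imidazole-mediated silylation of the phenol gives an aryl silyl ether that is bulky enough to survive the basic coupling and that fluoride removes later together with the alkyl silyl ether.

Step 7
Reactants: 8 tert-butyl{[(1S,2R)-1-(3,4-dimethoxyphenyl)-2,3-dimethylbut-3-en-1-yl]oxy}dimethylsilane; 10 (4-bromo-2,6-dimethoxyphenoxy)tri(propan-2-yl)silane
Product: 12 tert-butyl{[(1S,2R,3R)-4-(3,5-dimethoxy-4-{[tri(propan-2-yl)silyl]oxy}phenyl)-1-(3,4-dimethoxyphenyl)-2,3-dimethylbutyl]oxy}dimethylsilane, via B-alkyl-9-BBN borane 11 (not isolated)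
Conditions: 9-BBN, THF, 0 → 50 °C; then 10, Pd(OAc)2, SPhos, K3PO4, H2O, THF, 65 °C
Reagents that add atoms: none
Why: Anti-Markovnikov hydroboration with 9-BBN should take place on the alkene face opposite the bulky silyloxy(aryl)methyl group, in the conformer whose C3 hydrogen lies in the alkene plane (allylic strain model), which sets C4 with its methyl destined to be cis to the C3 methyl in the ring, and the primary alkylborane 11 then undergoes B-alkyl Suzuki–Miyaura coupling with the aryl bromide under a bulky electron-rich phosphine that outruns β-hydride elimination.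

Step 8
Reactants: 12 tert-butyl{[(1S,2R,3R)-4-(3,5-dimethoxy-4-{[tri(propan-2-yl)silyl]oxy}phenyl)-1-(3,4-dimethoxyphenyl)-2,3-dimethylbutyl]oxy}dimethylsilane
Product: 13 4-[(2R,3R,4S)-4-(3,4-dimethoxyphenyl)-4-hydroxy-2,3-dimethylbutyl]-2,6-dimethoxyphenol
Conditions: Bu4NF, AcOH, THF, rt → 40 °C
Reagents that add atoms: none
Why: Fluoride-mediated desilylation should cleave the aryl and the benzylic silyl ether in one operation, the acetic acid buffer keeping the electron-rich phenol from standing as its air-sensitive phenoxide, and no stereocentre is involved.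

Step 9
Reactants: 13 4-[(2R,3R,4S)-4-(3,4-dimethoxyphenyl)-4-hydroxy-2,3-dimethylbutyl]-2,6-dimethoxyphenol
Product: 15 4-[(2S,3S,4R,5S)-5-(3,4-dimethoxyphenyl)-3,4-dimethyloxolan-2-yl]-2,6-dimethoxyphenol, via para-quinone methide 14 (not isolated)
Conditions: Ag2O, CH2Cl2, rt, dark
Reagents that add atoms: none
Why: Ag2O takes two electrons and two protons from the 4-alkyl-2,6-dimethoxyphenol (phenoxyl radical, then loss of a C5 hydrogen) to give the para-quinone methide 14 with a planar methide carbon, and the C2 hydroxyl adds to that carbon in an oxa-1,6-conjugate addition that forms O1–C5 and restores the aromatic ring; the closest known reaction type is the Ag2O oxidation of 4-alkyl-2,6-dimethoxyphenols to para-quinone methides with intramolecular capture by a hydroxyl group. The oxolane closes in a 5-exo-trig mode. The new C5 centre is controlled by the C4 methyl, backed by the C3 methyl and the C2 aryl group on the same face: the aryl-bearing methide carbon turns away from that face, so the C5 aryl group should end up trans to the C4 methyl, and because the addition is reversible through the phenoxide the same isomer is also the thermodynamic one. The step needs selectivity between the two electron-rich rings and between the two benzylic positions, and the substrate provides it: only the C5 ring has a free para-hydroxyl, its ortho positions are blocked by methoxy groups so that radical coupling is shut off, and the C2 carbinol cannot ionise under these neutral conditions, so its cis relationship to C3 stays untouched.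

Step 10
Reactants: 15 4-[(2S,3S,4R,5S)-5-(3,4-dimethoxyphenyl)-3,4-dimethyloxolan-2-yl]-2,6-dimethoxyphenol
Product: 16 ligraminol A, (2S,3R,4S,5S)-2-(3,4-dimethoxyphenyl)-3,4-dimethyl-5-(3,4,5-trimethoxyphenyl)oxolane
Conditions: MeI, K2CO3, acetone, reflux
Reagents that add atoms: iodomethane, CI
Why: Williamson O-methylation of the only acidic group, the hindered phenol, should give the third methoxy group without affecting the four ring stereocentres.

**Compound list**

1 | 3,4-dimethoxybenzaldehyde | COc1ccc(C=O)cc1OC | starting material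
2 | (4S)-4-benzyl-3-propanoyl-1,3-oxazolidin-2-one | CCC(=O)N1C(=O)OC[C@@H]1Cc1ccccc1 | starting material
3 | (4S)-4-benzyl-3-[(1Z)-1-[(dibutylboranyl)oxy]prop-1-en-1-yl]-1,3-oxazolidin-2-one | CCCCB(CCCC)O/C(=C\C)N1C(=O)OC[C@@H]1Cc1ccccc1 | intermediate
4 | (4S)-4-benzyl-3-[(2S,3S)-3-(3,4-dimethoxyphenyl)-3-hydroxy-2-methylpropanoyl]-1,3-oxazolidin-2-one | COc1ccc(cc1OC)[C@@H](O)[C@H](C)C(=O)N1C(=O)OC[C@@H]1Cc1ccccc1 | intermediate
5 | (2S,3S)-3-(3,4-dimethoxyphenyl)-3-hydroxy-N-methoxy-N,2-dimethylpropanamide | COc1ccc(cc1OC)[C@@H](O)[C@H](C)C(=O)N(C)OC | intermediate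
6 | (2S,3S)-3-{[tert-butyl(dimethyl)silyl]oxy}-3-(3,4-dimethoxyphenyl)-N-methoxy-N,2-dimethylpropanamide | COc1ccc(cc1OC)[C@@H](O[Si](C)(C)C(C)(C)C)[C@H](C)C(=O)N(C)OC | intermediate
7 | (3S,4S)-4-{[tert-butyl(dimethyl)silyl]oxy}-4-(3,4-dimethoxyphenyl)-3-methylbutan-2-one | COc1ccc(cc1OC)[C@@H](O[Si](C)(C)C(C)(C)C)[C@H](C)C(C)=O | intermediate
8 | tert-butyl{[(1S,2R)-1-(3,4-dimethoxyphenyl)-2,3-dimethylbut-3-en-1-yl]oxy}dimethylsilane | COc1ccc(cc1OC)[C@@H](O[Si](C)(C)C(C)(C)C)[C@H](C)C(C)=C | intermediate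
9 | 4-bromo-2,6-dimethoxyphenol | COc1cc(Br)cc(OC)c1O | starting material
10 | (4-bromo-2,6-dimethoxyphenoxy)tri(propan-2-yl)silane | COc1cc(Br)cc(OC)c1O[Si](C(C)C)(C(C)C)C(C)C | intermediate
11 | 9-[(2R,3R,4S)-4-{[tert-butyl(dimethyl)silyl]oxy}-4-(3,4-dimethoxyphenyl)-2,3-dimethylbutyl]-9-borabicyclo[3.3.1]nonane | COc1ccc(cc1OC)[C@@H](O[Si](C)(C)C(C)(C)C)[C@H](C)[C@H](C)CB1C2CCCC1CCC2 | intermediate
12 | tert-butyl{[(1S,2R,3R)-4-(3,5-dimethoxy-4-{[tri(propan-2-yl)silyl]oxy}phenyl)-1-(3,4-dimethoxyphenyl)-2,3-dimethylbutyl]oxy}dimethylsilane | COc1ccc(cc1OC)[C@@H](O[Si](C)(C)C(C)(C)C)[C@H](C)[C@H](C)Cc1cc(OC)c(O[Si](C(C)C)(C(C)C)C(C)C)c(OC)c1 | intermediate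
13 | 4-[(2R,3R,4S)-4-(3,4-dimethoxyphenyl)-4-hydroxy-2,3-dimethylbutyl]-2,6-dimethoxyphenol | COc1ccc(cc1OC)[C@@H](O)[C@H](C)[C@H](C)Cc1cc(OC)c(O)c(OC)c1 | intermediate
14 | 4-[(2R,3R,4S)-4-(3,4-dimethoxyphenyl)-4-hydroxy-2,3-dimethylbutylidene]-2,6-dimethoxycyclohexa-2,5-dien-1-one | COc1ccc(cc1OC)[C@@H](O)[C@H](C)[C@H](C)C=C1C=C(OC)C(=O)C(OC)=C1 | intermediate
15 | 4-[(2S,3S,4R,5S)-5-(3,4-dimethoxyphenyl)-3,4-dimethyloxolan-2-yl]-2,6-dimethoxyphenol | COc1ccc([C@H]2O[C@H](c3cc(OC)c(O)c(OC)c3)[C@@H](C)[C@H]2C)cc1OC | intermediate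
16 | ligraminol A, (2S,3R,4S,5S)-2-(3,4-dimethoxyphenyl)-3,4-dimethyl-5-(3,4,5-trimethoxyphenyl)oxolane | COc1ccc([C@H]2O[C@H](c3cc(OC)c(OC)c(OC)c3)[C@@H](C)[C@H]2C)cc1OC | target

**Step count and risks**

Total step count: 10. Longest linear sequence: 9 steps (steps 1–5 and 7–10); step 6 is a one-step side branch.

Step 7. The hydroboration may discriminate poorly between the two alkene faces, because in a 1,1-disubstituted alkene the allylic strain that fixes the reactive conformer is weak; the C4 epimer would then be carried through the coupling. The fallback sets C4 by catalyst-controlled hydrogenation of a trisubstituted alkene instead. It sets out from Weinreb amide 6. Reduction with i-Bu2AlH (THF, −78 °C) should give (2S,3S)-3-{[tert-butyl(dimethyl)silyl]oxy}-3-(3,4-dimethoxyphenyl)-2-methylpropanal F1. Ohira–Bestmann homologation (dimethyl (1-diazo-2-oxopropyl)phosphonate, K2CO3, MeOH) should give the alkyne tert-butyl{[(1S,2R)-1-(3,4-dimethoxyphenyl)-2-methylbut-3-yn-1-yl]oxy}dimethylsilane F2. Zirconium-catalysed syn-carboalumination (AlMe3, Cp2ZrCl2, CH2Cl2) should give the alkenylalane [(1E,3R,4S)-4-{[tert-butyl(dimethyl)silyl]oxy}-4-(3,4-dimethoxyphenyl)-2,3-dimethylbut-1-en-1-yl]dimethylalumane F3. This is coupled in the same flask with aryl bromide 10 (Pd(PPh3)4, ZnCl2, THF) to the styrene tert-butyl{[(1S,2R,3E)-4-(3,5-dimethoxy-4-{[tri(propan-2-yl)silyl]oxy}phenyl)-1-(3,4-dimethoxyphenyl)-2,3-dimethylbut-3-en-1-yl]oxy}dimethylsilane F4. Hydrogenation of F4 (H2, [Ir(cod)(L)][B(C6H3(CF3)2)4] with L a chiral phosphine–oxazoline, CH2Cl2) should set C4 under reagent control; the ligand enantiomer is chosen for the matched case, and the strong allylic 1,3-strain of the trisubstituted alkene works in the same direction. The sequence comes back to the route at compound 12.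

Step 9. The quinone methide may tautomerise to the 4-alkenylphenol by loss of the C4 hydrogen before the hydroxyl adds, or the product, itself a 4-alkyl-2,6-dimethoxyphenol, may be oxidised a second time. The fallback reaches the same O1–C5 closure through the same quinone methide without an oxidant, from a C5 carbinol. It sets out from alkene 8. Hydroboration and oxidation (9-BBN, THF; NaOH, H2O2) should give (2S,3R,4S)-4-{[tert-butyl(dimethyl)silyl]oxy}-4-(3,4-dimethoxyphenyl)-2,3-dimethylbutan-1-ol F5, and Dess–Martin oxidation (CH2Cl2, rt) the aldehyde (2S,3R,4S)-4-{[tert-butyl(dimethyl)silyl]oxy}-4-(3,4-dimethoxyphenyl)-2,3-dimethylbutanal F6. Bromine–lithium exchange on 10 (n-BuLi, THF, −78 °C) gives (3,5-dimethoxy-4-{[tri(propan-2-yl)silyl]oxy}phenyl)lithium F7. Its addition to F6 should give, as a mixture of C5 epimers that does not matter, (2S,3R,4S)-4-{[tert-butyl(dimethyl)silyl]oxy}-1-(3,5-dimethoxy-4-{[tri(propan-2-yl)silyl]oxy}phenyl)-4-(3,4-dimethoxyphenyl)-2,3-dimethylbutan-1-ol F8. Desilylation (Bu4NF, AcOH, THF) should give 4-[(2S,3R,4S)-4-(3,4-dimethoxyphenyl)-1,4-dihydroxy-2,3-dimethylbutyl]-2,6-dimethoxyphenol F9. Catalytic pyridinium p-toluenesulfonate (CH2Cl2, rt) should then dehydrate only the para-hydroxybenzylic alcohol to quinone methide 14, which the C2 hydroxyl captures as in the main route. The sequence comes back at compound 15.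

Step 5. The basic ylide may enolise the α-branched ketone, which would epimerise C3 or expel the β-silyloxy group. The fallback replaces the ylide by a two-stage Peterson methylenation with a nucleophile of low basicity. It sets out from ketone 7. Addition of Me3SiCH2MgCl in the presence of anhydrous CeCl3 (THF, −78 °C) should give, as a mixture of carbinol epimers that does not matter, (3S,4S)-4-{[tert-butyl(dimethyl)silyl]oxy}-4-(3,4-dimethoxyphenyl)-2,3-dimethyl-1-(trimethylsilyl)butan-2-ol F10. Elimination with KH (THF, 0 °C → rt) then comes back to the route at compound 8.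

**Further compounds**

F1 | step 7 | (2S,3S)-3-{[tert-butyl(dimethyl)silyl]oxy}-3-(3,4-dimethoxyphenyl)-2-methylpropanal | COc1ccc(cc1OC)[C@@H](O[Si](C)(C)C(C)(C)C)[C@H](C)C=O
F2 | step 7 | tert-butyl{[(1S,2R)-1-(3,4-dimethoxyphenyl)-2-methylbut-3-yn-1-yl]oxy}dimethylsilane | COc1ccc(cc1OC)[C@@H](O[Si](C)(C)C(C)(C)C)[C@H](C)C#C
F3 | step 7 | [(1E,3R,4S)-4-{[tert-butyl(dimethyl)silyl]oxy}-4-(3,4-dimethoxyphenyl)-2,3-dimethylbut-1-en-1-yl]dimethylalumane | COc1ccc(cc1OC)[C@@H](O[Si](C)(C)C(C)(C)C)[C@H](C)/C(C)=C/[Al](C)C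
F4 | step 7 | tert-butyl{[(1S,2R,3E)-4-(3,5-dimethoxy-4-{[tri(propan-2-yl)silyl]oxy}phenyl)-1-(3,4-dimethoxyphenyl)-2,3-dimethylbut-3-en-1-yl]oxy}dimethylsilane | COc1ccc(cc1OC)[C@@H](O[Si](C)(C)C(C)(C)C)[C@H](C)/C(C)=C/c1cc(OC)c(O[Si](C(C)C)(C(C)C)C(C)C)c(OC)c1
F5 | step 9 | (2S,3R,4S)-4-{[tert-butyl(dimethyl)silyl]oxy}-4-(3,4-dimethoxyphenyl)-2,3-dimethylbutan-1-ol | COc1ccc(cc1OC)[C@@H](O[Si](C)(C)C(C)(C)C)[C@H](C)[C@H](C)CO
F6 | step 9 | (2S,3R,4S)-4-{[tert-butyl(dimethyl)silyl]oxy}-4-(3,4-dimethoxyphenyl)-2,3-dimethylbutanal | COc1ccc(cc1OC)[C@@H](O[Si](C)(C)C(C)(C)C)[C@H](C)[C@H](C)C=O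
F7 | step 9 | (3,5-dimethoxy-4-{[tri(propan-2-yl)silyl]oxy}phenyl)lithium | [Li]c1cc(OC)c(O[Si](C(C)C)(C(C)C)C(C)C)c(OC)c1
F8 | step 9 | (2S,3R,4S)-4-{[tert-butyl(dimethyl)silyl]oxy}-1-(3,5-dimethoxy-4-{[tri(propan-2-yl)silyl]oxy}phenyl)-4-(3,4-dimethoxyphenyl)-2,3-dimethylbutan-1-ol (both C1 epimers) | COc1ccc(cc1OC)[C@@H](O[Si](C)(C)C(C)(C)C)[C@H](C)[C@H](C)C(O)c1cc(OC)c(O[Si](C(C)C)(C(C)C)C(C)C)c(OC)c1
F9 | step 9 | 4-[(2S,3R,4S)-4-(3,4-dimethoxyphenyl)-1,4-dihydroxy-2,3-dimethylbutyl]-2,6-dimethoxyphenol (both C1 epimers) | COc1ccc(cc1OC)[C@@H](O)[C@H](C)[C@H](C)C(O)c1cc(OC)c(O)c(OC)c1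
F10 | step 5 | (3S,4S)-4-{[tert-butyl(dimethyl)silyl]oxy}-4-(3,4-dimethoxyphenyl)-2,3-dimethyl-1-(trimethylsilyl)butan-2-ol (both C2 epimers) | COc1ccc(cc1OC)[C@@H](O[Si](C)(C)C(C)(C)C)[C@H](C)C(C)(O)C[Si](C)(C)C
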